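The cyclohexene carbons are labelled C3 (bearing OAc), C4 (gem-dimethyl), C5 (chain-bearing), C10 and C1 (the ring alkene, C10 methylated) and C2; chain carbons continue C6, C7, C8, C9, C11. The C3–O and C5–C6 bonds lie on the same ring face, flanking C4, so O3 and C7 can be joined as an unsaturated six-membered lactone and the ring cut at C5–C10. Forward, a reductive Heck closure of a (Z)-vinyl iodide onto lactone carbon C5 forms the carbocycle (6-exo), the C5 stereocentre and the endocyclic C1=C10 alkene together. The precursor is (6S)-6-[(2Z)-3-iodobut-2-en-1-yl]-5,5-dimethyl-5,6-dihydro-2H-pyran-2-one; the bridged lactone later opens to the C3 alcohol and a C7 handle.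

Key step: step 10

Assumption: the (S)-SEGPHOS-modified iridium catalyst is taken to give the (3S) carbinol 5; the sense is to be confirmed by Mosher ester analysis of 5, and the (R)-ligand is used without other change should it prove opposite.

Step 1
Reactants: 1 propane-1,3-diol
Product: 2 3-[(4-methoxybenzyl)oxy]propan-1-ol
Conditions: NaH (1 equiv), 4-methoxybenzyl chloride (1 equiv), Bu4NI (cat.), diol (3 equiv), THF–DMF, 0 °C → rt
Reagents that add atoms: 4-methoxybenzyl chloride, COc1ccc(CCl)cc1
Why: Williamson ether synthesis on the symmetrical diol, run with excess diol so that statistical mono-alkylation should dominate over bis-ether formation.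

Step 2
Reactants: 2 3-[(4-methoxybenzyl)oxy]propan-1-ol; 3 3-methylbuta-1,2-diene
Product: 5 (3S)-1-[(4-methoxybenzyl)oxy]-4,4-dimethylhex-5-en-3-ol, via 3-[(4-methoxybenzyl)oxy]propanal 4 (not isolated)
Conditions: cyclometalated π-allyl iridium C,O-benzoate catalyst (5 mol %; from [Ir(cod)Cl]2, (S)-SEGPHOS, 4-cyano-3-nitrobenzoic acid, allyl acetate, Cs2CO3), toluene, 60 °C, sealed tube
Reagents that add atoms: none
Why: Iridium-catalysed transfer-hydrogenative carbonyl tert-prenylation from the alcohol oxidation level, in which dehydrogenation of 2 gives aldehyde 4 and an iridium hydride that hydrometalates the allene, and the 1,1-dimethylallyl iridium adds through its substituted terminus in a closed chair transition state whose aldehyde face is chosen by the chiral bisphosphine, setting C3 as (S).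

Step 3
Reactants: 5 (3S)-1-[(4-methoxybenzyl)oxy]-4,4-dimethylhex-5-en-3-ol
Product: 6 tert-butyl{[(3S)-1-[(4-methoxybenzyl)oxy]-4,4-dimethylhex-5-en-3-yl]oxy}dimethylsilane
Conditions: TBSOTf, 2,6-lutidine, CH2Cl2, −78 → 0 °C
Reagents that add atoms: tert-butyldimethylsilyl trifluoromethanesulfonate, CC(C)(C)[Si](C)(C)OS(=O)(=O)C(F)(F)F
Why: Silylation with the silyl triflate and a hindered pyridine base is fast enough for the secondary alcohol next to the quaternary carbon and should leave the PMB ether and the vinyl group untouched.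

Step 4
Reactants: 6 tert-butyl{[(3S)-1-[(4-methoxybenzyl)oxy]-4,4-dimethylhex-5-en-3-yl]oxy}dimethylsilane
Product: 7 (3S)-3-[(tert-butyldimethylsilyl)oxy]-4,4-dimethylhex-5-en-1-ol
Conditions: DDQ, CH2Cl2–pH 7 buffer, 0 °C → rt
Reagents that add atoms: none
Why: Oxidative PMB ether cleavage by DDQ (hydride abstraction at the electron-rich benzylic position, then hydrolysis) is selective over the TBS ether and the unactivated alkene under buffered conditions.

Step 5
Reactants: 7 (3S)-3-[(tert-butyldimethylsilyl)oxy]-4,4-dimethylhex-5-en-1-ol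
Product: 8 (3S)-3-[(tert-butyldimethylsilyl)oxy]-4,4-dimethylhex-5-enal
Conditions: Dess–Martin periodinane, NaHCO3, CH2Cl2, 0 °C → rt
Reagents that add atoms: none
Why: Dess–Martin oxidation stops at the aldehyde under buffered, non-basic conditions that should neither eliminate the β-silyloxy group nor touch the stereocentre.

Step 6
Reactants: 8 (3S)-3-[(tert-butyldimethylsilyl)oxy]-4,4-dimethylhex-5-enal
Product: 9 tert-butyl{[(4S,6Z)-7-iodo-3,3-dimethylocta-1,6-dien-4-yl]oxy}dimethylsilane
Conditions: EtPPh3I, n-BuLi, THF, rt; I2, −78 °C; NaN(SiMe3)2, −20 °C; then 8, −78 °C → −20 °C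
Reagents that add atoms: ethyltriphenylphosphonium iodide, CC[P+](c1ccccc1)(c1ccccc1)c1ccccc1.[I-]; iodine, II
Why: This is the α-methyl variant of the Stork–Zhao iodo-olefination (a Wittig reaction), in which the non-stabilised α-iodoethylidene ylide adds under kinetic control at low temperature through the cis-oxaphosphetane, so the alkene should form with iodine cis to the chain, that is (Z), with the future C10 methyl already in place.

Step 7
Reactants: 9 tert-butyl{[(4S,6Z)-7-iodo-3,3-dimethylocta-1,6-dien-4-yl]oxy}dimethylsilane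
Product: 10 (4S,6Z)-7-iodo-3,3-dimethylocta-1,6-dien-4-ol
Conditions: Bu4NF, THF, rt → 45 °C
Reagents that add atoms: none
Why: Fluoride-driven cleavage of the Si–O bond frees the alcohol, and the vinyl iodide and the terminal alkene are inert to Bu4NF.

Step 8
Reactants: 10 (4S,6Z)-7-iodo-3,3-dimethylocta-1,6-dien-4-ol; 11 acryloyl chloride
Product: 12 (4S,6Z)-7-iodo-3,3-dimethylocta-1,6-dien-4-yl prop-2-enoate
Conditions: iPr2NEt, DMAP (cat.), CH2Cl2, −20 → 0 °C
Reagents that add atoms: none
Why: DMAP-catalysed O-acylation of the hindered secondary alcohol with the acid chloride leaves the configuration at the carbinol carbon unchanged.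

Step 9
Reactants: 12 (4S,6Z)-7-iodo-3,3-dimethylocta-1,6-dien-4-yl prop-2-enoate
Product: 13 (6S)-6-[(2Z)-3-iodobut-2-en-1-yl]-5,5-dimethyl-5,6-dihydro-2H-pyran-2-one
Conditions: second-generation Grubbs catalyst RuCl2(=CHPh)(PCy3)(H2IMes) (5–10 mol %), toluene (high dilution), 80 °C
Reagents that add atoms: none
Why: Ring-closing metathesis between the acrylate and the vinyl group on the quaternary carbon should close the six-membered unsaturated lactone with loss of ethene, helped by the gem-dimethyl (Thorpe–Ingold) effect, while the trisubstituted vinyl iodide is too hindered and electron-poor to engage the ruthenium carbene.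

Step 10
Reactants: 13 (6S)-6-[(2Z)-3-iodobut-2-en-1-yl]-5,5-dimethyl-5,6-dihydro-2H-pyran-2-one
Product: 14 (1S,5R)-6,9,9-trimethyl-2-oxabicyclo[3.3.1]non-6-en-3-one
Conditions: Pd(OAc)2 (10 mol %), PPh3 (20 mol %), HCO2Na (1.5 equiv), Bu4NCl, DMF, 80 °C
Reagents that add atoms: none
Why: Zerovalent palladium, formed in the flask from Pd(OAc)2 and PPh3, inserts into the C10–I bond with retention of the (Z) geometry, and the vinylpalladium then adds syn across the lactone alkene from the face of the axial arm, forging C5–C10 and leaving palladium on C6 as an enolate. Because H-5 is anti to palladium and a C5=C6 alkene would sit at a bridgehead, β-hydride elimination is shut off, so formate displaces iodide, loses CO2 and delivers hydride to C6 with return of zerovalent palladium. The closest known reaction type is the intramolecular reductive Heck (formal conjugate vinylation) of vinyl iodides onto cyclic enones and enoates. The one ring closed, the carbocycle C3–C2–C1=C10–C5–C4, forms in the 6-exo-trig mode and leaves the lactone as the second bridge of a 2-oxabicyclo[3.3.1]nonene. The new stereocentre C5 is set by the tether: the three-atom arm on C3 can reach C5 only on the face cis to the C3–C2 bond, so (S)-C3 enforces (R)-C5. The step needs attack at the β-carbon and insertion faster than formate reduction of the vinylpalladium; the 6-exo geometry, the enoate polarisation and the gem-dimethyl group at C4, which favours the axial-arm conformer, secure this, and the (Z)-iodide guarantees that C1=C10 lies inside the new ring.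

Step 11
Reactants: 14 (1S,5R)-6,9,9-trimethyl-2-oxabicyclo[3.3.1]non-6-en-3-one
Product: 15 (1S,5R)-5-(2-hydroxyethyl)-4,6,6-trimethylcyclohex-3-en-1-ol
Conditions: LiAlH4, THF, 0 °C → rt
Reagents that add atoms: none
Why: Hydride reduction of the lactone (ester reduction) opens the bridge to the C3,C7 diol without affecting the isolated trisubstituted alkene or either stereocentre.

Step 12
Reactants: 15 (1S,5R)-5-(2-hydroxyethyl)-4,6,6-trimethylcyclohex-3-en-1-ol
Product: 16 (1S,5R)-5-(2-iodoethyl)-4,6,6-trimethylcyclohex-3-en-1-ol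
Conditions: PPh3, imidazole, I2 (premixed), CH2Cl2, 0 °C; then 15
Reagents that add atoms: iodine, II
Why: Appel-type iodination (Garegg–Samuelsson conditions) with the preformed phosphonium reagent should convert only the unhindered primary alcohol by SN2 displacement, the secondary alcohol beside C4 being too hindered to be activated and no free iodine being left to attack the ring alkene.

Step 13
Reactants: 16 (1S,5R)-5-(2-iodoethyl)-4,6,6-trimethylcyclohex-3-en-1-ol
Product: 17 tert-butyl{[(1S,5R)-5-(2-iodoethyl)-4,6,6-trimethylcyclohex-3-en-1-yl]oxy}dimethylsilane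
Conditions: TBSOTf, 2,6-lutidine, CH2Cl2, −78 → 0 °C
Reagents that add atoms: tert-butyldimethylsilyl trifluoromethanesulfonate, CC(C)(C)[Si](C)(C)OS(=O)(=O)C(F)(F)F
Why: Silyl triflate silylation masks the C3 hydroxyl before the basic steps, which prevents Williamson closure of a C3 alkoxide onto C7, and the primary iodide does not react with the reagents at low temperature.

Step 14
Reactants: 17 tert-butyl{[(1S,5R)-5-(2-iodoethyl)-4,6,6-trimethylcyclohex-3-en-1-yl]oxy}dimethylsilane
Product: 18 {[(1S,5R)-5-(but-3-yn-1-yl)-4,6,6-trimethylcyclohex-3-en-1-yl]oxy}(tert-butyl)dimethylsilane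
Conditions: LiC≡CH·H2NCH2CH2NH2, DMSO, rt
Reagents that add atoms: lithium acetylide–ethylenediamine complex, [Li+].[C-]#C.NCCN
Why: SN2 alkylation of lithium acetylide by the unhindered primary iodide in a dipolar aprotic solvent adds C8 and C9, and the TBS ether withstands the base.

Step 15
Reactants: 18 {[(1S,5R)-5-(but-3-yn-1-yl)-4,6,6-trimethylcyclohex-3-en-1-yl]oxy}(tert-butyl)dimethylsilane
Product: 20 tert-butyl{[(1S,5R)-5-[(3E)-4-iodo-3-methylbut-3-en-1-yl]-4,6,6-trimethylcyclohex-3-en-1-yl]oxy}dimethylsilane, via (E)-alkenyldimethylalane 19 (not isolated)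
Conditions: AlMe3 (2.5 equiv), Cp2ZrCl2 (0.3 equiv), CH2Cl2, 0 °C → rt; then I2, THF, −30 → 0 °C
Reagents that add atoms: trimethylaluminium, C[Al](C)C; iodine, II
Why: Negishi zirconium-catalysed carboalumination adds methyl and aluminium syn across the terminal alkyne with aluminium on the terminal carbon, and iodinolysis of the C–Al bond with retention should give the (E)-vinyl iodide, fixing the C8=C9 geometry.

Step 16
Reactants: 21 (2E,6E)-farnesol
Product: 22 (2E,6E)-3,7,11-trimethyldodeca-2,6,10-trienal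
Conditions: MnO2 (excess), CH2Cl2, rt
Reagents that add atoms: none
Why: MnO2 oxidises the allylic alcohol selectively to the enal under neutral heterogeneous conditions without isomerising the alkenes.

Step 17
Reactants: 22 (2E,6E)-3,7,11-trimethyldodeca-2,6,10-trienal
Product: 23 (3E,7E)-4,8,12-trimethyltrideca-1,3,7,11-tetraene
Conditions: Ph3PCH3Br, n-BuLi, THF, 0 °C; then 22, −78 °C → rt
Reagents that add atoms: methyltriphenylphosphonium bromide, C[P+](c1ccccc1)(c1ccccc1)c1ccccc1.[Br-]
Why: Wittig methylenation with the non-stabilised ylide turns the aldehyde into a terminal vinyl group and leaves the (E)-trisubstituted alkenes unchanged.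

Step 18
Reactants: 23 (3E,7E)-4,8,12-trimethyltrideca-1,3,7,11-tetraene; 20 tert-butyl{[(1S,5R)-5-[(3E)-4-iodo-3-methylbut-3-en-1-yl]-4,6,6-trimethylcyclohex-3-en-1-yl]oxy}dimethylsilane
Product: 25 tert-butyldimethyl{[(1S,5R)-4,6,6-trimethyl-5-[(3E,7E,11E)-3,8,12,16-tetramethylheptadeca-3,7,11,15-tetraen-1-yl]cyclohex-3-en-1-yl]oxy}silane, via B-alkyl-9-BBN adduct 24 (not isolated)
Conditions: 23, 9-BBN, THF, 0 °C → rt; then 20, PdCl2(dppf) (5 mol %), AsPh3 (10 mol %), aq. Cs2CO3, DMF–THF, rt → 45 °C
Reagents that add atoms: none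
Why: The bulky 9-BBN hydroborates only the monosubstituted terminal alkene of 23 with boron on the terminal carbon, and B-alkyl Suzuki–Miyaura coupling of borane 24 with vinyl iodide 20 should form the C9–C11 bond with retention of the (E) geometry.

Step 19
Reactants: 25 tert-butyldimethyl{[(1S,5R)-4,6,6-trimethyl-5-[(3E,7E,11E)-3,8,12,16-tetramethylheptadeca-3,7,11,15-tetraen-1-yl]cyclohex-3-en-1-yl]oxy}silane
Product: 26 (1S,5R)-4,6,6-trimethyl-5-[(3E,7E,11E)-3,8,12,16-tetramethylheptadeca-3,7,11,15-tetraen-1-yl]cyclohex-3-en-1-ol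
Conditions: Bu4NF, THF, rt → 50 °C
Reagents that add atoms: none
Why: Fluoride desilylation frees the C3 hydroxyl, and the skipped polyene carries nothing sensitive to Bu4NF.

Step 20
Reactants: 26 (1S,5R)-4,6,6-trimethyl-5-[(3E,7E,11E)-3,8,12,16-tetramethylheptadeca-3,7,11,15-tetraen-1-yl]cyclohex-3-en-1-ol
Product: 27 (1S,5R)-4,6,6-trimethyl-5-[(3E,7E,11E)-3,8,12,16-tetramethylheptadeca-3,7,11,15-tetraen-1-yl]cyclohex-3-en-1-yl acetate
Conditions: Ac2O, pyridine, DMAP (cat.), CH2Cl2, rt
Reagents that add atoms: acetic anhydride, CC(=O)OC(C)=O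
Why: DMAP-catalysed acetylation of the secondary alcohol proceeds with retention at C3 and should give the target acetate.

Compound list
1 | propane-1,3-diol | OCCCO | starting material
2 | 3-[(4-methoxybenzyl)oxy]propan-1-ol | COc1ccc(COCCCO)cc1 | intermediate
3 | 3-methylbuta-1,2-diene | CC(C)=C=C | starting material
4 | 3-[(4-methoxybenzyl)oxy]propanal (not isolated) | COc1ccc(COCCC=O)cc1 | intermediate
5 | (3S)-1-[(4-methoxybenzyl)oxy]-4,4-dimethylhex-5-en-3-ol | COc1ccc(COCC[C@H](O)C(C)(C)C=C)cc1 | intermediate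
6 | tert-butyl{[(3S)-1-[(4-methoxybenzyl)oxy]-4,4-dimethylhex-5-en-3-yl]oxy}dimethylsilane | COc1ccc(COCC[C@H](O[Si](C)(C)C(C)(C)C)C(C)(C)C=C)cc1 | intermediate
7 | (3S)-3-[(tert-butyldimethylsilyl)oxy]-4,4-dimethylhex-5-en-1-ol | OCC[C@H](O[Si](C)(C)C(C)(C)C)C(C)(C)C=C | intermediate
8 | (3S)-3-[(tert-butyldimethylsilyl)oxy]-4,4-dimethylhex-5-enal | O=CC[C@H](O[Si](C)(C)C(C)(C)C)C(C)(C)C=C | intermediate
9 | tert-butyl{[(4S,6Z)-7-iodo-3,3-dimethylocta-1,6-dien-4-yl]oxy}dimethylsilane | C=CC(C)(C)[C@H](C/C=C(/C)I)O[Si](C)(C)C(C)(C)C | intermediate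
10 | (4S,6Z)-7-iodo-3,3-dimethylocta-1,6-dien-4-ol | C=CC(C)(C)[C@H](C/C=C(/C)I)O | intermediate
11 | acryloyl chloride | C=CC(=O)Cl | starting material
12 | (4S,6Z)-7-iodo-3,3-dimethylocta-1,6-dien-4-yl prop-2-enoate | C=CC(=O)O[C@@H](C/C=C(/C)I)C(C)(C)C=C | intermediate
13 | (6S)-6-[(2Z)-3-iodobut-2-en-1-yl]-5,5-dimethyl-5,6-dihydro-2H-pyran-2-one | O=C1C=CC(C)(C)[C@H](C/C=C(/C)I)O1 | intermediate
14 | (1S,5R)-6,9,9-trimethyl-2-oxabicyclo[3.3.1]non-6-en-3-one | O=C1C[C@@H]2C(C)=CC[C@H](O1)C2(C)C | intermediate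
15 | (1S,5R)-5-(2-hydroxyethyl)-4,6,6-trimethylcyclohex-3-en-1-ol | OCC[C@@H]1C(C)=CC[C@H](O)C1(C)C | intermediate
16 | (1S,5R)-5-(2-iodoethyl)-4,6,6-trimethylcyclohex-3-en-1-ol | ICC[C@@H]1C(C)=CC[C@H](O)C1(C)C | intermediate
17 | tert-butyl{[(1S,5R)-5-(2-iodoethyl)-4,6,6-trimethylcyclohex-3-en-1-yl]oxy}dimethylsilane | ICC[C@@H]1C(C)=CC[C@H](O[Si](C)(C)C(C)(C)C)C1(C)C | intermediate
18 | {[(1S,5R)-5-(but-3-yn-1-yl)-4,6,6-trimethylcyclohex-3-en-1-yl]oxy}(tert-butyl)dimethylsilane | C#CCC[C@@H]1C(C)=CC[C@H](O[Si](C)(C)C(C)(C)C)C1(C)C | intermediate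
19 | [(1E)-4-{(1R,5S)-5-[(tert-butyldimethylsilyl)oxy]-2,6,6-trimethylcyclohex-2-en-1-yl}-2-methylbut-1-en-1-yl]dimethylalumane (not isolated) | C[Al](C)/C=C(\C)CC[C@@H]1C(C)=CC[C@H](O[Si](C)(C)C(C)(C)C)C1(C)C | intermediate
20 | tert-butyl{[(1S,5R)-5-[(3E)-4-iodo-3-methylbut-3-en-1-yl]-4,6,6-trimethylcyclohex-3-en-1-yl]oxy}dimethylsilane | I/C=C(\C)CC[C@@H]1C(C)=CC[C@H](O[Si](C)(C)C(C)(C)C)C1(C)C | intermediate
21 | (2E,6E)-farnesol, (2E,6E)-3,7,11-trimethyldodeca-2,6,10-trien-1-ol | CC(C)=CCC/C(C)=C/CC/C(C)=C/CO | starting material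
22 | (2E,6E)-3,7,11-trimethyldodeca-2,6,10-trienal | CC(C)=CCC/C(C)=C/CC/C(C)=C/C=O | intermediate
23 | (3E,7E)-4,8,12-trimethyltrideca-1,3,7,11-tetraene | CC(C)=CCC/C(C)=C/CC/C(C)=C/C=C | intermediate
24 | 9-[(3E,7E)-4,8,12-trimethyltrideca-3,7,11-trien-1-yl]-9-borabicyclo[3.3.1]nonane (not isolated) | CC(C)=CCC/C(C)=C/CC/C(C)=C/CCB1C2CCCC1CCC2 | intermediate
25 | tert-butyldimethyl{[(1S,5R)-4,6,6-trimethyl-5-[(3E,7E,11E)-3,8,12,16-tetramethylheptadeca-3,7,11,15-tetraen-1-yl]cyclohex-3-en-1-yl]oxy}silane | CC(C)(C)[Si](C)(C)O[C@H]1CC=C(C)[C@@H](CC/C(C)=C/CC/C=C(\C)CC/C=C(\C)CCC=C(C)C)C1(C)C | intermediate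
26 | (1S,5R)-4,6,6-trimethyl-5-[(3E,7E,11E)-3,8,12,16-tetramethylheptadeca-3,7,11,15-tetraen-1-yl]cyclohex-3-en-1-ol | O[C@H]1CC=C(C)[C@@H](CC/C(C)=C/CC/C=C(\C)CC/C=C(\C)CCC=C(C)C)C1(C)C | intermediate
27 | (1S,5R)-4,6,6-trimethyl-5-[(3E,7E,11E)-3,8,12,16-tetramethylheptadeca-3,7,11,15-tetraen-1-yl]cyclohex-3-en-1-yl acetate (CNP0313409.1) | CC(=O)O[C@H]1CC=C(C)[C@@H](CC/C(C)=C/CC/C=C(\C)CC/C=C(\C)CCC=C(C)C)C1(C)C | target

Total step count: 20. Longest linear sequence: 18 steps (steps 1–15, then 18–20); steps 16 and 17 make the side-chain fragment.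

Steps most likely to fail

Step 10. The vinylpalladium may be reduced by formate before it inserts, or insertion may stall at the hindered β-carbon beside C4, so that de-iodinated lactone accumulates. The fallback sets out from 13 and replaces the organopalladium pathway by a radical chain: Bu3SnH added slowly with AIBN in benzene at 80 °C should generate the C10 vinyl radical, which closes 6-exo-trig onto C5 of the enoate, and the resulting α-acyl radical takes hydrogen from Bu3SnH. The tether enforces the same cis relationship, and inversion of the vinyl radical is harmless because the alkene ends up inside the ring. The route is rejoined directly at 14, so this detour makes no new compound (F0).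

Step 6. (Z) selectivity may erode, the ylide may lose iodine, or base may eliminate the β-silyloxy group from the aldehyde. The fallback sets out from 8: Corey–Fuchs dibromomethylenation (CBr4, PPh3, 2,6-lutidine, CH2Cl2, 0 °C) should give tert-butyl{[(4S)-7,7-dibromo-3,3-dimethylhepta-1,6-dien-4-yl]oxy}dimethylsilane F1. Trans-selective Negishi mono-methylation (MeZnBr, PdCl2(DPEphos), THF–DMF, 0 °C → rt) then replaces the bromide trans to the chain and leaves tert-butyl{[(4S,6Z)-7-bromo-3,3-dimethylocta-1,6-dien-4-yl]oxy}dimethylsilane F2. Copper-catalysed halide exchange with retention of geometry (NaI, CuI, N,N′-dimethylethane-1,2-diamine, dioxane, 110 °C) returns to the route at 9.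

Step 9. Ring closure may be slow because one alkene is neopentylic and the other electron-poor, so that catalyst decay or intermolecular metathesis competes. The fallback sets out from 10: esterification with diethylphosphonoacetic acid (DCC, DMAP, CH2Cl2) should give (4S,6Z)-7-iodo-3,3-dimethylocta-1,6-dien-4-yl (diethoxyphosphoryl)acetate F3. Lemieux–Johnson cleavage (OsO4 cat., NaIO4, 2,6-lutidine, dioxane–water) of the monosubstituted alkene, which is more electron-rich and less hindered than the iodoalkene, gives the non-enolisable aldehyde (3S,5Z)-6-iodo-2,2-dimethyl-1-oxohept-5-en-3-yl (diethoxyphosphoryl)acetate F4. Intramolecular Horner–Wadsworth–Emmons olefination under Masamune–Roush conditions (LiCl, iPr2NEt, MeCN) closes the unsaturated lactone and rejoins the route at 13.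

Further compounds
F0 | step 10 | none | none
F1 | step 6 | tert-butyl{[(4S)-7,7-dibromo-3,3-dimethylhepta-1,6-dien-4-yl]oxy}dimethylsilane | C=CC(C)(C)[C@H](CC=C(Br)Br)O[Si](C)(C)C(C)(C)C
F2 | step 6 | tert-butyl{[(4S,6Z)-7-bromo-3,3-dimethylocta-1,6-dien-4-yl]oxy}dimethylsilane | C=CC(C)(C)[C@H](C/C=C(/C)Br)O[Si](C)(C)C(C)(C)C
F3 | step 9 | (4S,6Z)-7-iodo-3,3-dimethylocta-1,6-dien-4-yl (diethoxyphosphoryl)acetate | CCOP(=O)(OCC)CC(=O)O[C@@H](C/C=C(/C)I)C(C)(C)C=C
F4 | step 9 | (3S,5Z)-6-iodo-2,2-dimethyl-1-oxohept-5-en-3-yl (diethoxyphosphoryl)acetate | CCOP(=O)(OCC)CC(=O)O[C@@H](C/C=C(/C)I)C(C)(C)C=O
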